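## Retrosynthetic overview

- Ring C (the pyranone) is closed last through O1–C2, from an enaminone whose C2 comes from DMF dimethyl acetal. The C3–C1' bond comes from palladium-catalysed enolate arylation of the diprenylated ring A methyl ketone with an 8-bromochromene (rings B and D).
- The dimethylpyran ring (ring D) is disconnected at the aryl C2'–O bond. A 2'-fluoride is converted into the aryne C1'≡C2'; the tertiary alkoxide on the cis-alkenyl arm at C3' adds to C2', and the carbanion left on C1' is brominated in the same flask.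
- Enabling feature: in ring B the ether oxygen sits on C2', between C1' (bonded to C3 of ring C) and C3' (carrying the cis CH=CH–CMe2 arm). One aryne therefore delivers both the O–C2' bond and the coupling handle on C1'. The 4'-oxygen on the other side of C3' lets a coumarin lactone act as a temporary ring that fixes the cis alkene.
- Order of ring formation: ring B (bought) → temporary lactone ring (step 1, opened in step 2) → ring D (step 4) → ring A joined (step 7, prenyl groups from step 5) → ring C (step 9).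

Key step: step 4

Remark: locants C1'–C6' refer to ring B of the isoflavone (C1' bonded to C3 of ring C); the two numbered starting materials and all reagents named under Conditions are taken as commercial.

## Route

Step 1
Reactants: 1 2-fluoro-6-hydroxybenzaldehyde
Product: 2 5-fluoro-2H-chromen-2-one (5-fluorocoumarin)
Conditions: Ph3P=CHCO2Et, PhNEt2, rt → reflux
Reagents that add atoms: ethyl (triphenylphosphoranylidene)acetate, CCOC(=O)C=P(c1ccccc1)(c1ccccc1)c1ccccc1
Why: Wittig olefination of the aldehyde, then thermal E/Z equilibration of the cinnamate and lactonisation onto the ortho phenol (one-pot coumarin synthesis), should give the lactone as a temporary ring that locks the future styrene double bond cis.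

Step 2
Reactants: 2 5-fluoro-2H-chromen-2-one
Product: 3 3-fluoro-2-[(1Z)-3-hydroxy-3-methylbut-1-en-1-yl]phenol
Conditions: MeLi (3 equiv), THF, −78 → 0 °C; pH 7 buffer
Reagents that add atoms: methyllithium, [Li]C
Why: Double 1,2-addition of the hard nucleophile MeLi to the lactone carbonyl (ester to tertiary alcohol via the methyl ketone) should open the temporary ring, install the gem-dimethyl carbinol and free the 4'-oxygen, with the cis geometry inherited from the ring.

Step 3
Reactants: 3 3-fluoro-2-[(1Z)-3-hydroxy-3-methylbut-1-en-1-yl]phenol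
Product: 4 (3Z)-4-{2-fluoro-6-[tri(propan-2-yl)silyloxy]phenyl}-2-methylbut-3-en-2-ol
Conditions: TIPSCl, imidazole, DMF, 0 °C → rt
Reagents that add atoms: chlorotri(propan-2-yl)silane (TIPSCl), CC(C)[Si](Cl)(C(C)C)C(C)C
Why: O-silylation should be selective for the acidic, accessible phenol over the tertiary alcohol, and the bulky TIPS ether is a poor directing group for the lithiation that follows.

Step 4
Reactants: 4 (3Z)-4-{2-fluoro-6-[tri(propan-2-yl)silyloxy]phenyl}-2-methylbut-3-en-2-ol
Product: 8 [(8-bromo-2,2-dimethyl-2H-chromen-5-yl)oxy]tri(propan-2-yl)silane, via dilithio fluoroarene 5 (not isolated), via aryne alkoxide 6 (not isolated), via chromenyllithium 7 (not isolated)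
Conditions: s-BuLi (2.2 equiv), THF, −78 °C; warm to −30 °C; BrCH2CH2Br, −78 °C → rt
Reagents that add atoms: 1,2-dibromoethane, BrCCBr
Why: s-BuLi should first form the lithium alkoxide and then lithiate C1', the only hydrogen-bearing position next to fluorine (C3' is substituted and the bulky silyl ether does not direct to C5'), giving 5, which loses LiF on warming to form aryne 6 with the strained C1'≡C2' bond. The tertiary alkoxide held by the cis-alkenyl arm on C3' then adds in the ring plane to C2', the only aryne carbon it can reach (6-exo-dig with respect to the in-plane π bond), which closes the pyran ring through the aryl C2'–O bond and leaves the carbanion on C1' as aryllithium 7; 1,2-dibromoethane transfers bromine to C1'. The closest known reaction types are the elimination–addition ring closure of a tethered alkoxide onto an aryne and the anionic benzyne cyclisation with electrophilic capture of the new aryllithium. No stereocentre is formed, and the cis geometry needed for closure was fixed by the lactone ring of 2. The step needs site selectivity in the lithiation and in the addition to the aryne, secured by the single ortho hydrogen of the fluoride and by the tether length; it also needs the aryllithium to survive until the quench, which is why an alkyllithium base (conjugate acid butane) is used and not an amide base.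

Step 5
Reactants: 9 1-(2,4,6-trihydroxyphenyl)ethan-1-one
Product: 10 1-[2,4,6-trihydroxy-3,5-bis(3-methylbut-2-en-1-yl)phenyl]ethan-1-one
Conditions: prenyl bromide (2.2 equiv), 10% aq KOH, 0 °C → rt
Reagents that add atoms: 1-bromo-3-methylbut-2-ene (prenyl bromide), CC(C)=CCBr
Why: C-alkylation of the phloroglucinol-type phenolate (C-prenylation) at the two equivalent free ring positions should give the diprenyl ketone, the aqueous medium favouring C- over O-alkylation.

Step 6
Reactants: 10 1-[2,4,6-trihydroxy-3,5-bis(3-methylbut-2-en-1-yl)phenyl]ethan-1-one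
Product: 11 1-[2,4,6-tris(methoxymethoxy)-3,5-bis(3-methylbut-2-en-1-yl)phenyl]ethan-1-one
Conditions: NaH, MOMCl, DMF, 0 °C → rt
Reagents that add atoms: chloromethyl methyl ether (MOMCl), COCCl
Why: Williamson-type O-alkylation of the three phenoxides (NaH is needed for the chelated ortho hydroxyls) should mask all acidic OH groups for the enolate chemistry.

Step 7
Reactants: 11 1-[2,4,6-tris(methoxymethoxy)-3,5-bis(3-methylbut-2-en-1-yl)phenyl]ethan-1-one; 8 [(8-bromo-2,2-dimethyl-2H-chromen-5-yl)oxy]tri(propan-2-yl)silane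
Product: 12 2-{2,2-dimethyl-5-[tri(propan-2-yl)silyloxy]-2H-chromen-8-yl}-1-[2,4,6-tris(methoxymethoxy)-3,5-bis(3-methylbut-2-en-1-yl)phenyl]ethan-1-one
Conditions: Pd2(dba)3, XPhos, K3PO4, toluene, 90 °C
Reagents that add atoms: none
Why: Palladium-catalysed α-arylation of the methyl ketone enolate (oxidative addition of the aryl bromide to zerovalent palladium, enolate binding, reductive elimination) should form the C3–C1' bond of the deoxybenzoin, the bulky biaryl phosphine favouring monoarylation and the weak base sparing the aryl silyl ether.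

Step 8
Reactants: 12 2-{2,2-dimethyl-5-[tri(propan-2-yl)silyloxy]-2H-chromen-8-yl}-1-[2,4,6-tris(methoxymethoxy)-3,5-bis(3-methylbut-2-en-1-yl)phenyl]ethan-1-one
Product: 13 (2E)-3-(dimethylamino)-2-{2,2-dimethyl-5-[tri(propan-2-yl)silyloxy]-2H-chromen-8-yl}-1-[2,4,6-tris(methoxymethoxy)-3,5-bis(3-methylbut-2-en-1-yl)phenyl]prop-2-en-1-one
Conditions: Me2NCH(OMe)2, toluene, 100 °C
Reagents that add atoms: N,N-dimethylformamide dimethyl acetal, COC(OC)N(C)C
Why: Condensation of the activated benzylic methylene with the amide acetal (enaminone formation) should supply C2 of ring C; the push-pull double bond is expected as the E isomer, and its geometry is of no consequence because it is consumed in the ring closure.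

Step 9
Reactants: 13 (2E)-3-(dimethylamino)-2-{2,2-dimethyl-5-[tri(propan-2-yl)silyloxy]-2H-chromen-8-yl}-1-[2,4,6-tris(methoxymethoxy)-3,5-bis(3-methylbut-2-en-1-yl)phenyl]prop-2-en-1-one
Product: 14 3-{2,2-dimethyl-5-[tri(propan-2-yl)silyloxy]-2H-chromen-8-yl}-5,7-dihydroxy-6,8-bis(3-methylbut-2-en-1-yl)-4H-chromen-4-one
Conditions: HCl (1.25 M in MeOH), THF, 40 °C
Reagents that add atoms: none
Why: Acid methanolysis of the three MOM acetals should free an ortho phenol that adds to the protonated enaminone and expels dimethylamine (addition–elimination, the standard deoxybenzoin-to-isoflavone closure of ring C through O1–C2), either ortho hydroxyl giving the same product by symmetry.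

Step 10
Reactants: 14 3-{2,2-dimethyl-5-[tri(propan-2-yl)silyloxy]-2H-chromen-8-yl}-5,7-dihydroxy-6,8-bis(3-methylbut-2-en-1-yl)-4H-chromen-4-one
Product: 15 Kanzonol L, 5,7-dihydroxy-3-(5-hydroxy-2,2-dimethyl-2H-chromen-8-yl)-6,8-bis(3-methylbut-2-en-1-yl)-4H-chromen-4-one
Conditions: Bu4NF, AcOH, THF, 0 °C
Reagents that add atoms: none
Why: Fluoride-mediated cleavage of the aryl silyl ether (Si–F bond formation), buffered with acetic acid to protect the polyphenol, should release the 4'-hydroxyl and give the target.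

## Compound list

1 | 2-fluoro-6-hydroxybenzaldehyde | O=Cc1c(O)cccc1F | starting material
2 | 5-fluoro-2H-chromen-2-one | O=C1C=Cc2c(F)cccc2O1 | intermediate
3 | 3-fluoro-2-[(1Z)-3-hydroxy-3-methylbut-1-en-1-yl]phenol | CC(C)(O)/C=C\c1c(O)cccc1F | intermediate
4 | (3Z)-4-{2-fluoro-6-[tri(propan-2-yl)silyloxy]phenyl}-2-methylbut-3-en-2-ol | CC(C)(O)/C=C\c1c(O[Si](C(C)C)(C(C)C)C(C)C)cccc1F | intermediate
5 | lithium (3Z)-4-{2-fluoro-3-lithio-6-[tri(propan-2-yl)silyloxy]phenyl}-2-methylbut-3-en-2-olate | [Li]OC(C)(C)/C=C\c1c(O[Si](C(C)C)(C(C)C)C(C)C)ccc([Li])c1F | intermediate (not isolated)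
6 | lithium (3Z)-2-methyl-4-{2,3-didehydro-6-[tri(propan-2-yl)silyloxy]phenyl}but-3-en-2-olate (aryne across C1'–C2') | [Li]OC(C)(C)/C=C\C1=C(O[Si](C(C)C)(C(C)C)C(C)C)C=CC#C1 | intermediate (not isolated)
7 | {2,2-dimethyl-5-[tri(propan-2-yl)silyloxy]-2H-chromen-8-yl}lithium | [Li]c1ccc(O[Si](C(C)C)(C(C)C)C(C)C)c2C=CC(C)(C)Oc12 | intermediate (not isolated)
8 | [(8-bromo-2,2-dimethyl-2H-chromen-5-yl)oxy]tri(propan-2-yl)silane | Brc1ccc(O[Si](C(C)C)(C(C)C)C(C)C)c2C=CC(C)(C)Oc12 | intermediate
9 | 1-(2,4,6-trihydroxyphenyl)ethan-1-one | CC(=O)c1c(O)cc(O)cc1O | starting material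
10 | 1-[2,4,6-trihydroxy-3,5-bis(3-methylbut-2-en-1-yl)phenyl]ethan-1-one | CC(=O)c1c(O)c(CC=C(C)C)c(O)c(CC=C(C)C)c1O | intermediate
11 | 1-[2,4,6-tris(methoxymethoxy)-3,5-bis(3-methylbut-2-en-1-yl)phenyl]ethan-1-one | CC(=O)c1c(OCOC)c(CC=C(C)C)c(OCOC)c(CC=C(C)C)c1OCOC | intermediate
12 | 2-{2,2-dimethyl-5-[tri(propan-2-yl)silyloxy]-2H-chromen-8-yl}-1-[2,4,6-tris(methoxymethoxy)-3,5-bis(3-methylbut-2-en-1-yl)phenyl]ethan-1-one | O=C(Cc1ccc(O[Si](C(C)C)(C(C)C)C(C)C)c2C=CC(C)(C)Oc12)c1c(OCOC)c(CC=C(C)C)c(OCOC)c(CC=C(C)C)c1OCOC | intermediate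
13 | (2E)-3-(dimethylamino)-2-{2,2-dimethyl-5-[tri(propan-2-yl)silyloxy]-2H-chromen-8-yl}-1-[2,4,6-tris(methoxymethoxy)-3,5-bis(3-methylbut-2-en-1-yl)phenyl]prop-2-en-1-one | CN(C)/C=C(\c1ccc(O[Si](C(C)C)(C(C)C)C(C)C)c2C=CC(C)(C)Oc12)C(=O)c1c(OCOC)c(CC=C(C)C)c(OCOC)c(CC=C(C)C)c1OCOC | intermediate
14 | 3-{2,2-dimethyl-5-[tri(propan-2-yl)silyloxy]-2H-chromen-8-yl}-5,7-dihydroxy-6,8-bis(3-methylbut-2-en-1-yl)-4H-chromen-4-one | CC(C)=CCc1c(O)c(CC=C(C)C)c2occ(-c3ccc(O[Si](C(C)C)(C(C)C)C(C)C)c4c3OC(C)(C)C=C4)c(=O)c2c1O | intermediate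
15 | Kanzonol L, 5,7-dihydroxy-3-(5-hydroxy-2,2-dimethyl-2H-chromen-8-yl)-6,8-bis(3-methylbut-2-en-1-yl)-4H-chromen-4-one | CC(C)=CCc1c(O)c(CC=C(C)C)c2occ(-c3ccc(O)c4c3OC(C)(C)C=C4)c(=O)c2c1O | target

## Step count and risks

Total steps: 10. Longest linear sequence: 8 (steps 1, 2, 3, 4, 7, 8, 9, 10).

Steps most likely to fail:

1. Step 4. The aryllithium on C1' may be lost before bromine transfer (proton capture from the medium), or s-BuLi may add to the aryne or to the styrene-type double bond instead of acting only as a base. The fallback sets out from 4 and comes back at 8 by separating ring closure from the functionalisation of C1'. Treatment of 4 with lithium 2,2,6,6-tetramethylpiperidide (3 equiv, THF, −78 → 0 °C) runs the same elimination–addition under amide-base conditions, where the amine formed reprotonates C1', and should give [(2,2-dimethyl-2H-chromen-5-yl)oxy]tri(propan-2-yl)silane F1. Directed ortho-lithiation of F1 next to the ring oxygen (n-BuLi, TMEDA, Et2O, 0 °C; the other oxygen-flanked position is shielded by the silyl ether) and quench with 1,2-dibromoethane should then lead to 8.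

2. Step 7. Oxidative addition and reductive elimination with the hindered, electron-rich aryl bromide may be slow, so that self-condensation of the ketone, double arylation or loss of the silyl ether competes. The fallback sets out from 11 and 8 and comes back at 13 by replacing the enolate arylation with a cross-coupling of a vinyl iodide. Ketone 11 with Me2NCH(OMe)2 (toluene, 100 °C) should give (2E)-3-(dimethylamino)-1-[2,4,6-tris(methoxymethoxy)-3,5-bis(3-methylbut-2-en-1-yl)phenyl]prop-2-en-1-one F2. N-Iodosuccinimide (1 equiv, CH2Cl2, −20 °C) should iodinate the push-pull double bond, which is far more nucleophilic than the prenyl groups, to (2Z)-3-(dimethylamino)-2-iodo-1-[2,4,6-tris(methoxymethoxy)-3,5-bis(3-methylbut-2-en-1-yl)phenyl]prop-2-en-1-one F3. Bromide 8 is converted by bromine–lithium exchange (n-BuLi, THF, −78 °C) and 2-isopropoxy-4,4,5,5-tetramethyl-1,3,2-dioxaborolane into {[2,2-dimethyl-8-(4,4,5,5-tetramethyl-1,3,2-dioxaborolan-2-yl)-2H-chromen-5-yl]oxy}tri(propan-2-yl)silane F4. Suzuki–Miyaura coupling of F3 with F4 (Pd(dppf)Cl2, K3PO4, dioxane, 80 °C) should give 13.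

3. Step 9. While the three acetals are methanolysed, a freed phenol may add under acid catalysis to a neighbouring prenyl double bond (chroman formation), or methanol may add across the chromene double bond. The fallback sets out from 10 and 8 and comes back at 15 with a fluoride-labile protecting group on ring A, so that no strong acid is needed. Ketone 10 with NaH and 2-(trimethylsilyl)ethoxymethyl chloride (DMF, 0 °C → rt) should give 1-[3,5-bis(3-methylbut-2-en-1-yl)-2,4,6-tris{[2-(trimethylsilyl)ethoxy]methoxy}phenyl]ethan-1-one F5. Enolate arylation with 8 under the conditions of step 7 should give 2-{2,2-dimethyl-5-[tri(propan-2-yl)silyloxy]-2H-chromen-8-yl}-1-[3,5-bis(3-methylbut-2-en-1-yl)-2,4,6-tris{[2-(trimethylsilyl)ethoxy]methoxy}phenyl]ethan-1-one F6. Condensation with Me2NCH(OMe)2 should give (2E)-3-(dimethylamino)-2-{2,2-dimethyl-5-[tri(propan-2-yl)silyloxy]-2H-chromen-8-yl}-1-[3,5-bis(3-methylbut-2-en-1-yl)-2,4,6-tris{[2-(trimethylsilyl)ethoxy]methoxy}phenyl]prop-2-en-1-one F7. Excess Bu4NF (DMPU–THF, 60 °C), followed by acidification with AcOH, should remove all four silicon-based groups and close ring C to give 15 directly.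

## Further compounds

F1 | step 4 | [(2,2-dimethyl-2H-chromen-5-yl)oxy]tri(propan-2-yl)silane | CC1(C)C=Cc2c(O[Si](C(C)C)(C(C)C)C(C)C)cccc2O1
F2 | step 7 | (2E)-3-(dimethylamino)-1-[2,4,6-tris(methoxymethoxy)-3,5-bis(3-methylbut-2-en-1-yl)phenyl]prop-2-en-1-one | CN(C)/C=C/C(=O)c1c(OCOC)c(CC=C(C)C)c(OCOC)c(CC=C(C)C)c1OCOC
F3 | step 7 | (2Z)-3-(dimethylamino)-2-iodo-1-[2,4,6-tris(methoxymethoxy)-3,5-bis(3-methylbut-2-en-1-yl)phenyl]prop-2-en-1-one | CN(C)/C=C(\I)C(=O)c1c(OCOC)c(CC=C(C)C)c(OCOC)c(CC=C(C)C)c1OCOC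
F4 | step 7 | {[2,2-dimethyl-8-(4,4,5,5-tetramethyl-1,3,2-dioxaborolan-2-yl)-2H-chromen-5-yl]oxy}tri(propan-2-yl)silane | CC1(C)OB(OC1(C)C)c1ccc(O[Si](C(C)C)(C(C)C)C(C)C)c2C=CC(C)(C)Oc12
F5 | step 9 | 1-[3,5-bis(3-methylbut-2-en-1-yl)-2,4,6-tris{[2-(trimethylsilyl)ethoxy]methoxy}phenyl]ethan-1-one | CC(=O)c1c(OCOCC[Si](C)(C)C)c(CC=C(C)C)c(OCOCC[Si](C)(C)C)c(CC=C(C)C)c1OCOCC[Si](C)(C)C
F6 | step 9 | 2-{2,2-dimethyl-5-[tri(propan-2-yl)silyloxy]-2H-chromen-8-yl}-1-[3,5-bis(3-methylbut-2-en-1-yl)-2,4,6-tris{[2-(trimethylsilyl)ethoxy]methoxy}phenyl]ethan-1-one | O=C(Cc1ccc(O[Si](C(C)C)(C(C)C)C(C)C)c2C=CC(C)(C)Oc12)c1c(OCOCC[Si](C)(C)C)c(CC=C(C)C)c(OCOCC[Si](C)(C)C)c(CC=C(C)C)c1OCOCC[Si](C)(C)C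
F7 | step 9 | (2E)-3-(dimethylamino)-2-{2,2-dimethyl-5-[tri(propan-2-yl)silyloxy]-2H-chromen-8-yl}-1-[3,5-bis(3-methylbut-2-en-1-yl)-2,4,6-tris{[2-(trimethylsilyl)ethoxy]methoxy}phenyl]prop-2-en-1-one | CN(C)/C=C(\c1ccc(O[Si](C(C)C)(C(C)C)C(C)C)c2C=CC(C)(C)Oc12)C(=O)c1c(OCOCC[Si](C)(C)C)c(CC=C(C)C)c(OCOCC[Si](C)(C)C)c(CC=C(C)C)c1OCOCC[Si](C)(C)C
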